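The easy mistake with this flask is to follow the target as if it were what the substrate makes. The substrate really makes a pool of target and isomer, and the reagent attacks the target part of that pool.

in all of them: substrate 1.0 mM; time 1.0 min; volume of the second phase over the first 1.0
- Friday's: reagent in the second phase 0.600 equiv
- Wednesday's: reagent in the second phase 1.20 equiv
- Sunday's: reagent in the second phase 2.50 equiv
- Tuesday's: reagent in the second phase 5.00 equiv

    target ⇌ isomer of the product (K1 = 0.87, k1 = 0.13 s⁻¹)
    substrate + reagent in the reaction phase → target (k2 = 100 M⁻¹ s⁻¹)
    reagent in the reaction phase + target → over-reacted product (k3 = 14 M⁻¹ s⁻¹)
    2 reagent in the reaction phase → homo dimer (k4 = 32 M⁻¹ s⁻¹)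
    reagent in the reaction phase ⇌ reagent in the second phase, rate k5*([reagent in the reaction phase] - [reagent in the second phase]/K5) per volume of the first phase (K5 = 0.66, k5 = 0.026 s⁻¹)

- two of one species on the left: rate k times its square, two consumed each time
- in the second phase: reagent in the second phase; everything else is in the first
- charges count per volume of the first phase; a concentration in a rate is the amount of a species over the volume of its own phase; every rate counts per litre of the first phase
- "hardly changes" means that all values lie within two and a half points (for a concentration: within two and a half percent of the largest)
- run time (Friday's): 1.0 min

* amount of target at the end, in percent of the substrate charged for Friday's, Wednesday's, Sunday's, Tuesday's, in this order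
* how the row runs (rises all the way / hardly changes / falls all the way / rises, then falls / falls, then rises)

Minutes of the meeting. I opened at the board with the pair target and isomer. It relaxes with a half-life of 2.48 s, shorter than the run of 1.0 min, so I held that it stands close to equilibrium while the run lasts, which is thermodynamic control of the pair. The target's share of the pool, one over one plus the constant, is then 0.535, above the even split.

The colleague minding selectivity asked when the pool stops growing. She noted that both attacks carry the reagent in the reaction phase, so it cancels: the pool gains while substrate times 100 M⁻¹ s⁻¹ beats target times 14 M⁻¹ s⁻¹. I wrote the target as its share of the pool and got 0.0749, the turn fraction, which is the substrate over the pool at which gain and loss are equal. The zero of this scale is the statistical case, a reagent blind between substrate and target acting on an evenly split pair, where the turn stands at 0.5. A selectivity factor of 7.14 brings it far below that.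

The colleague minding supply objected that a ratio gives no clock, since the reagent has to come over from the second phase. I answered for the two ends of the row. In Friday's flask the reagent is the limiting reagent at 0.600 equiv, so the substrate over the pool stays at 0.667 or higher, above the turn, and Friday's pool is still growing at the end. Tuesday's charge of 5.00 equiv sets no such floor. I scored a rise that tops out by Friday's floor over the turn, a rise all the way by the same reckoning at Tuesday's charge, where it comes out below zero, and the other options by small marks made from the turn. So I committed to the shape rises, then falls, and to no figures.

The forecast did give figures: 22.5%, 35.5%, 43% and 40%, with the shape rises, then falls, and it called the top “a gap of only a few points”.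

The flask gives 21.6%, 34.7%, 43.0% and 39.6%, a row of the shape rises, then falls, with the turn read at 2.7 equiv. The forecast stands on Tuesday's lying 3.4 percentage points under Sunday's, and a run reversing that gap is what it takes to prove it wrong. At the end of Sunday's flask the substrate over the pool is 0.111, above the turn fraction of 0.0749. At the end of Tuesday's flask it is 0.0148, below it, with over-reacted product at 24.1%.

(All constants are those of an exercise; the flask was simulated.)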